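**Retrosynthetic overview**

1. End game: the target comes from its 5,7-bis(methoxymethyl) ether with the C4 carbonyl masked as a 1,3-dithiane; only two unmasking steps follow the key step.
2. Key disconnection: ring C is opened at C3–C4 and at O1–C8a together. C2, C3 and O1 go back to an (R)-aryloxirane (a temporary three-membered ring that carries the only stereocentre), C4 to a lithiated 2-aryl-1,3-dithiane (acyl anion), and C8a to one end of an aryne C8≡C8a of ring A.
3. Enabling feature: in ring A, H8 lies between C8a and the oxygen-bearing C7. With fluorine on C8a it is the most acidic ring proton, so the aryne can be unveiled beside the side chain, and both the tether and the inductive pull of O7 send the C2 alkoxide to C8a. C3 is an unsubstituted methylene, so the oxirane is opened at its terminal carbon without touching C2.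
4. Fragments: the ring A dithiane from 5-fluororesorcinol (formylation, thioacetal, acetal protection); the ring B oxirane from 2-chloro-4'-hydroxyacetophenone and geraniol (Mitsunobu ether, asymmetric transfer hydrogenation, ring closure).
5. Ring order: rings A and B are bought; the dithiane ring (step 2) and the oxirane (step 6) are temporary; ring C, the only ring of the target that is made, is closed in step 7.

Key step: step 7

Remark: the stereocentre is C2 of the chromanone and is read from the SMILES as S; "geranyl" below means (2E)-3,7-dimethylocta-2,6-dien-1-yl.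

**Route**

Step 1
Reactants: 1 5-fluorobenzene-1,3-diol
Product: 3 2-fluoro-4,6-dihydroxybenzaldehyde, via aryl iminium chloride 2 (not isolated)
Conditions: POCl3, DMF, MeCN, −15 °C to rt; then H2O, 50 °C
Reagents that add atoms: N,N-dimethylformamide CN(C)C=O; water O
Why: Vilsmeier–Haack formylation, which on resorcinols goes para to one hydroxyl and ortho to the other (the two such positions are equivalent here and both lie next to fluorine) and not between the hydroxyls, as in the orcinol series.

Step 2
Reactants: 3 2-fluoro-4,6-dihydroxybenzaldehyde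
Product: 4 4-(1,3-dithian-2-yl)-5-fluorobenzene-1,3-diol
Conditions: HS(CH2)3SH, BF3·OEt2 (0.3 equiv), CH2Cl2/Et2O, 0 °C to rt
Reagents that add atoms: propane-1,3-dithiol SCCCS
Why: Lewis-acid-catalysed dithioacetalisation of an aryl aldehyde, which tolerates free phenols and turns the formyl carbon into the masked acyl anion needed in the key step.

Step 3
Reactants: 4 4-(1,3-dithian-2-yl)-5-fluorobenzene-1,3-diol
Product: 5 2-[2-fluoro-4,6-bis(methoxymethoxy)phenyl]-1,3-dithiane
Conditions: MeOCH2Cl, i-Pr2NEt, CH2Cl2, 0 °C to rt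
Reagents that add atoms: chloromethyl methyl ether COCCl
Why: O-alkylation of both phenols to methoxymethyl acetals, which withstand lithium amides and aryllithiums and acidify the neighbouring ring proton.

Step 4
Reactants: 6 2-chloro-1-(4-hydroxyphenyl)ethan-1-one; 7 geraniol, (2E)-3,7-dimethylocta-2,6-dien-1-ol
Product: 8 2-chloro-1-[4-(geranyloxy)phenyl]ethan-1-one
Conditions: PPh3, diisopropyl azodicarboxylate, THF, 0 °C to rt
Reagents that add atoms: none
Why: Mitsunobu etherification of an acidic para-acyl phenol by a primary allylic alcohol (SN2 at C1 of geraniol, so the E alkene stays in place), chosen because no free phenoxide is present that could attack the chloromethyl ketone.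

Step 5
Reactants: 8 2-chloro-1-[4-(geranyloxy)phenyl]ethan-1-one
Product: 9 (1R)-2-chloro-1-[4-(geranyloxy)phenyl]ethan-1-ol
Conditions: Cp*RhCl[(S,S)-TsDPEN] (0.5 mol %), HCO2H/Et3N (5:2), EtOAc, rt
Reagents that add atoms: none
Why: Noyori–Ikariya asymmetric transfer hydrogenation of an aryl chloromethyl ketone, in which the (S,S)-diamine ligand fixes the carbonyl face that takes the hydride and should give the R chlorohydrin (the spatial analogue of the (S)-1-arylethanol obtained from aryl methyl ketones, R because CH2Cl outranks aryl), while the isolated alkenes are not reduced.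

Step 6
Reactants: 9 (1R)-2-chloro-1-[4-(geranyloxy)phenyl]ethan-1-ol
Product: 10 (2R)-2-[4-(geranyloxy)phenyl]oxirane
Conditions: KOtBu, THF, 0 °C; used at once without chromatography
Reagents that add atoms: none
Why: Intramolecular Williamson ring closure (3-exo-tet) of the alkoxide on the primary chloride, in which no bond to the stereocentre is broken, so the R configuration is kept.

Step 7
Reactants: 5 2-[2-fluoro-4,6-bis(methoxymethoxy)phenyl]-1,3-dithiane; 10 (2R)-2-[4-(geranyloxy)phenyl]oxirane
Product: 16 (2S)-2-[4-(geranyloxy)phenyl]-5,7-bis(methoxymethoxy)spiro[chromane-4,2'-[1,3]dithiane], via lithiated dithiane 11 (not isolated), via lithium alkoxide 12 (not isolated), via ortho-lithiated fluoroarene 13 (not isolated), via aryne 14 (not isolated), via 8-lithiochroman 15 (not isolated)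
Conditions: LiN(iPr)2 (1.05 equiv), THF, −78 to −30 °C; then 10, DMPU, −30 to 0 °C; then lithium 2,2,6,6-tetramethylpiperidide (2.2 equiv), −78 to 0 °C; then aq NH4Cl
Reagents that add atoms: none
Why: LiN(iPr)2 removes the most acidic proton of 5, the dithiane C–H flanked by two sulfurs and the aryl ring, and the carbanion 11 opens oxirane 10 by SN2 attack at its unsubstituted methylene carbon, which makes the C3–C4 bond and sets O1 free as lithium alkoxide 12. Lithium tetramethylpiperidide then removes H8, the ring A proton between fluorine and the C7 acetal oxygen (13), LiF leaves on warming, and the aryne 14 (C8≡C8a) is taken by the tethered alkoxide at C8a, which makes the O1–C8a bond and leaves aryllithium 15 for protonation on quench. The closest known reaction types are the Corey–Seebach alkylation of a 2-aryl-2-lithio-1,3-dithiane by a terminal epoxide and the base-induced intramolecular capture of an aryne by a side-chain alkoxide that gives chromans (Bunnett-type aryne ring closure). Ring C closes by 6-exo attack of oxygen on the aryne; attack at C8 would need a meta-bridged ring, and the inductive pull of O7 distorts the aryne in the same sense, so that the nucleophile enters at the carbon meta to O7 (C8a) and the carbanion develops at C8 beside it. No stereocentre is formed: C2 is brought in by 10 and no bond to it is made or broken, so the R oxirane becomes the 2S chroman (the descriptor changes only because the methylene carbon loses its oxygen). The step needs attack at the epoxide methylene and not at the benzylic carbon (secured by the bulk of the tertiary dithianyl anion and the absence of Lewis acid), dithiane metalation before ring metalation (secured by the acidity gap and by keeping the first two stages free of excess base), and a C4 centre that cannot enolise under base (the thioketal rules out retro-aldol cleavage and chalcone formation, the two ways in which C2 could racemise).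

Step 8
Reactants: 16 (2S)-2-[4-(geranyloxy)phenyl]-5,7-bis(methoxymethoxy)spiro[chromane-4,2'-[1,3]dithiane]
Product: 17 (2S)-2-[4-(geranyloxy)phenyl]-5,7-bis(methoxymethoxy)chroman-4-one
Conditions: MeI, CaCO3, MeCN/H2O (9:1), 45 °C
Reagents that add atoms: water O
Why: Thioacetal hydrolysis by S-methylation, helped by the electron-rich ring A that stabilises the thionium ion, under carbonate-buffered conditions that should leave the acetals, the alkenes and the C2 configuration alone.

Step 9
Reactants: 17 (2S)-2-[4-(geranyloxy)phenyl]-5,7-bis(methoxymethoxy)chroman-4-one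
Product: 19 (2S)-2-[4-(geranyloxy)phenyl]-5,7-dihydroxychroman-4-one (4'-O-geranylnaringenin), via bis(trimethylsilyl) ether 18 (not isolated)
Conditions: Me3SiOTf, 2,2'-bipyridyl, MeCN, 0 °C to rt; then H2O
Reagents that add atoms: none
Why: Silyl triflate–bipyridyl cleavage of aromatic methoxymethyl ethers, which turns each aryl acetal into an aryl silyl ether that is hydrolysed on work-up, is non-protic and should spare the allylic aryl ether, and does not open the chromanone, so C2 stays S.

**Compound list**

1 | 5-fluorobenzene-1,3-diol | Oc1cc(O)cc(F)c1 | starting material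
2 | N-[(2-fluoro-4,6-dihydroxyphenyl)methylidene]-N-methylmethanaminium chloride | C[N+](C)=Cc1c(O)cc(O)cc1F.[Cl-] | intermediate (not isolated)
3 | 2-fluoro-4,6-dihydroxybenzaldehyde | O=Cc1c(O)cc(O)cc1F | intermediate
4 | 4-(1,3-dithian-2-yl)-5-fluorobenzene-1,3-diol | Oc1cc(O)c(C2SCCCS2)c(F)c1 | intermediate
5 | 2-[2-fluoro-4,6-bis(methoxymethoxy)phenyl]-1,3-dithiane | COCOc1cc(OCOC)c(C2SCCCS2)c(F)c1 | intermediate
6 | 2-chloro-1-(4-hydroxyphenyl)ethan-1-one | O=C(CCl)c1ccc(O)cc1 | starting material
7 | geraniol, (2E)-3,7-dimethylocta-2,6-dien-1-ol | CC(C)=CCC/C(C)=C/CO | starting material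
8 | 2-chloro-1-[4-(geranyloxy)phenyl]ethan-1-one | CC(C)=CCC/C(C)=C/COc1ccc(C(=O)CCl)cc1 | intermediate
9 | (1R)-2-chloro-1-[4-(geranyloxy)phenyl]ethan-1-ol | CC(C)=CCC/C(C)=C/COc1ccc([C@@H](O)CCl)cc1 | intermediate
10 | (2R)-2-[4-(geranyloxy)phenyl]oxirane | CC(C)=CCC/C(C)=C/COc1ccc([C@@H]2CO2)cc1 | intermediate
11 | 2-[2-fluoro-4,6-bis(methoxymethoxy)phenyl]-2-lithio-1,3-dithiane | COCOc1cc(OCOC)c(C2([Li])SCCCS2)c(F)c1 | intermediate (not isolated)
12 | lithium (1S)-2-{2-[2-fluoro-4,6-bis(methoxymethoxy)phenyl]-1,3-dithian-2-yl}-1-[4-(geranyloxy)phenyl]ethan-1-olate | CC(C)=CCC/C(C)=C/COc1ccc([C@@H](O[Li])CC2(SCCCS2)c2c(F)cc(OCOC)cc2OCOC)cc1 | intermediate (not isolated)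
13 | alkoxide 12 lithiated at the ring carbon between fluorine and the acetal oxygen (3-lithio-2-fluoro-4,6-bis(methoxymethoxy)phenyl) | CC(C)=CCC/C(C)=C/COc1ccc([C@@H](O[Li])CC2(SCCCS2)c2c(F)c([Li])c(OCOC)cc2OCOC)cc1 | intermediate (not isolated)
14 | lithium (1S)-2-{2-[2,3-didehydro-4,6-bis(methoxymethoxy)phenyl]-1,3-dithian-2-yl}-1-[4-(geranyloxy)phenyl]ethan-1-olate (aryne) | CC(C)=CCC/C(C)=C/COc1ccc([C@@H](O[Li])CC2(SCCCS2)C3=C(OCOC)C=C(OCOC)C#C3)cc1 | intermediate (not isolated)
15 | (2S)-2-[4-(geranyloxy)phenyl]-8-lithio-5,7-bis(methoxymethoxy)spiro[chromane-4,2'-[1,3]dithiane] | CC(C)=CCC/C(C)=C/COc1ccc([C@@H]2CC3(SCCCS3)c3c(OCOC)cc(OCOC)c([Li])c3O2)cc1 | intermediate (not isolated)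
16 | (2S)-2-[4-(geranyloxy)phenyl]-5,7-bis(methoxymethoxy)spiro[chromane-4,2'-[1,3]dithiane] | CC(C)=CCC/C(C)=C/COc1ccc([C@@H]2CC3(SCCCS3)c3c(OCOC)cc(OCOC)cc3O2)cc1 | intermediate
17 | (2S)-2-[4-(geranyloxy)phenyl]-5,7-bis(methoxymethoxy)chroman-4-one | CC(C)=CCC/C(C)=C/COc1ccc([C@@H]2CC(=O)c3c(OCOC)cc(OCOC)cc3O2)cc1 | intermediate
18 | (2S)-2-[4-(geranyloxy)phenyl]-5,7-bis(trimethylsilyloxy)chroman-4-one | CC(C)=CCC/C(C)=C/COc1ccc([C@@H]2CC(=O)c3c(O[Si](C)(C)C)cc(O[Si](C)(C)C)cc3O2)cc1 | intermediate (not isolated)
19 | (2S)-2-[4-(geranyloxy)phenyl]-5,7-dihydroxychroman-4-one | CC(C)=CCC/C(C)=C/COc1ccc([C@@H]2CC(=O)c3c(O)cc(O)cc3O2)cc1 | target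

**Step count and risks**

Total steps: 9. Longest linear sequence: 6 steps (1 → 3 → 4 → 5 → 16 → 17 → 19; the branch from 6 and 7 is equally long).

Steps most likely to fail:

Step 7. In the third stage the aryne may be consumed by paths other than ring closure: addition of amide base or amine to the aryne, or base-induced 1,4-elimination or Wittig rearrangement of the allylic aryl ether. Fluoride may also be lost too early if H8 is metalated during the first stage. The fallback sets out from 5 and 10 and keeps only the epoxide opening. The flask is quenched with aq NH4Cl after the second stage, which gives (1S)-alcohol F1. F1 is unmasked with MeI and CaCO3 in aqueous MeCN to β-hydroxy ketone F2. Ring C is then closed by a classical intramolecular SNAr reaction (Cs2CO3, DMF, 0 °C to rt, kept cold to hold back retro-aldol cleavage). The fluorine of F2 is ortho to the ketone and meta to both acetal oxygens, so it is activated. This gives 17, where the route is rejoined.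

Step 9. The silyl triflate may ionise the allylic C–O bond of the geranyl aryl ether (loss or cyclisation of the side chain) before the less reactive C7 acetal is cleaved. The fallback sets out from diol 4 and carries ring A as 1-ethoxyethyl acetals, which are cleaved by a trace of weak acid. Diol 4 with ethyl vinyl ether and pyridinium p-toluenesulfonate (CH2Cl2, rt) gives bis(1-ethoxyethyl) dithiane F3 (mixture of acetal epimers, as are all later compounds of this branch). F3 is taken through the one-flask operation of step 7 with 10, by way of lithiated dithiane F4, lithium alkoxide F5, ortho-lithiated fluoroarene F6, aryne F7 and 8-lithiochroman F8, to spiro chroman F9. MeI and CaCO3 in aqueous MeCN then give chromanone F10. Pyridinium p-toluenesulfonate in MeOH at rt removes both acetals and gives 19, where the route ends.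

Step 4. PPh3 may be quaternised by the chloromethyl ketone in competition with betaine formation, and the allylic system may transpose (SN2′) to the linalyl ether. The fallback sets out from geraniol 7 and builds the ether before the chloride. PBr3 in Et2O at 0 °C gives geranyl bromide F11. F11 alkylates commercial 1-(4-hydroxyphenyl)ethan-1-one (K2CO3, acetone, rt) to give aryl methyl ketone F12. LiN(SiMe3)2 in THF at −78 °C forms lithium enolate F13, which is chlorinated in the flask with p-toluenesulfonyl chloride. This gives 8, where the route is rejoined.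

**Further compounds**

F1 | step 7 | (1S)-2-{2-[2-fluoro-4,6-bis(methoxymethoxy)phenyl]-1,3-dithian-2-yl}-1-[4-(geranyloxy)phenyl]ethan-1-ol | CC(C)=CCC/C(C)=C/COc1ccc([C@@H](O)CC2(SCCCS2)c2c(F)cc(OCOC)cc2OCOC)cc1
F2 | step 7 | (3S)-1-[2-fluoro-4,6-bis(methoxymethoxy)phenyl]-3-[4-(geranyloxy)phenyl]-3-hydroxypropan-1-one | CC(C)=CCC/C(C)=C/COc1ccc([C@@H](O)CC(=O)c2c(F)cc(OCOC)cc2OCOC)cc1
F3 | step 9 | 2-[2,4-bis(1-ethoxyethoxy)-6-fluorophenyl]-1,3-dithiane (acetal epimers) | CCOC(C)Oc1cc(OC(C)OCC)c(C2SCCCS2)c(F)c1
F4 | step 9 | 2-[2,4-bis(1-ethoxyethoxy)-6-fluorophenyl]-2-lithio-1,3-dithiane | CCOC(C)Oc1cc(OC(C)OCC)c(C2([Li])SCCCS2)c(F)c1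
F5 | step 9 | lithium (1S)-2-{2-[2,4-bis(1-ethoxyethoxy)-6-fluorophenyl]-1,3-dithian-2-yl}-1-[4-(geranyloxy)phenyl]ethan-1-olate | CC(C)=CCC/C(C)=C/COc1ccc([C@@H](O[Li])CC2(SCCCS2)c2c(F)cc(OC(C)OCC)cc2OC(C)OCC)cc1
F6 | step 9 | alkoxide F5 lithiated at the ring carbon between fluorine and the acetal oxygen | CC(C)=CCC/C(C)=C/COc1ccc([C@@H](O[Li])CC2(SCCCS2)c2c(F)c([Li])c(OC(C)OCC)cc2OC(C)OCC)cc1
F7 | step 9 | lithium (1S)-2-{2-[2,3-didehydro-4,6-bis(1-ethoxyethoxy)phenyl]-1,3-dithian-2-yl}-1-[4-(geranyloxy)phenyl]ethan-1-olate (aryne) | CC(C)=CCC/C(C)=C/COc1ccc([C@@H](O[Li])CC2(SCCCS2)C3=C(OC(C)OCC)C=C(OC(C)OCC)C#C3)cc1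
F8 | step 9 | (2S)-5,7-bis(1-ethoxyethoxy)-2-[4-(geranyloxy)phenyl]-8-lithiospiro[chromane-4,2'-[1,3]dithiane] | CC(C)=CCC/C(C)=C/COc1ccc([C@@H]2CC3(SCCCS3)c3c(OC(C)OCC)cc(OC(C)OCC)c([Li])c3O2)cc1
F9 | step 9 | (2S)-5,7-bis(1-ethoxyethoxy)-2-[4-(geranyloxy)phenyl]spiro[chromane-4,2'-[1,3]dithiane] | CC(C)=CCC/C(C)=C/COc1ccc([C@@H]2CC3(SCCCS3)c3c(OC(C)OCC)cc(OC(C)OCC)cc3O2)cc1
F10 | step 9 | (2S)-5,7-bis(1-ethoxyethoxy)-2-[4-(geranyloxy)phenyl]chroman-4-one | CC(C)=CCC/C(C)=C/COc1ccc([C@@H]2CC(=O)c3c(OC(C)OCC)cc(OC(C)OCC)cc3O2)cc1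
F11 | step 4 | geranyl bromide, (2E)-1-bromo-3,7-dimethylocta-2,6-diene | CC(C)=CCC/C(C)=C/CBr
F12 | step 4 | 1-[4-(geranyloxy)phenyl]ethan-1-one | CC(C)=CCC/C(C)=C/COc1ccc(C(C)=O)cc1
F13 | step 4 | lithium 1-[4-(geranyloxy)phenyl]ethen-1-olate | CC(C)=CCC/C(C)=C/COc1ccc(C(=C)O[Li])cc1
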